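The south run held 84.0% of its free monomer in chains at 80.0 min, from a charge of 0.300 mM of initiator, and I built my reckoning for both new flasks on that pair of numbers.

| flask | free monomer | transfer agent | initiator | remark | time |
|---|---|---|---|---|---|
| south | 20 mM | 2 mM | 1.5 mol% | run made earlier |  |
| Tuesday's | 20 mM | 2.00 mM | 1 mol% |  | 2.0 h |
| Saturday's | 60 mM | 2.00 mM | 1 mol% |  | 2.0 h |

- south (time / min: monomer in chains / %): 10.0: 60.7; 20.0: 75.3; 30.0: 80.0; 40.0: 84.3; 50.0: 82.6; 60.0: 83.8; 80.0: 84.0

(scatter of a reading: 1 percentage point)

- the average divides the monomer in chains by the number of chains begun, living and dead together
- the earlier runs do not show the number of chains; that part of a forecast is a guess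
- no earlier run changes the charge of initiator; that part of a forecast is a guess

* which of the two ends with the longer chains by the average number of monomer units in a chain (chains begun, living or dead) ("neither" if they lie within 10%) (Tuesday's / Saturday's / neither)
* average number of monomer units in a chain (chains begun, living or dead) at the end, Tuesday's
* average number of monomer units in a chain (chains begun, living or dead) at the end, Saturday's

First I asked whether the south run had stopped. From 40.0 min on, its readings stayed between 82.6% and 84.3%, with a scatter of 1 percentage point, so I read a level. Tuesday's has the same c(free monomer) and runs for 2.0 h, longer than that, so I reckoned both new flasks at their levels, though for Saturday's this was a guess.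

Then I asked how far a charge of initiator carries. I assumed that free monomer is lost in proportion to what is free, with a coefficient that fades as the run levels, so I took the logarithm of charged over left, which sums that coefficient over the run, and divided it by the initiator charged. I call this the reach of the initiator, 6.11 mM⁻¹, counting whatever was not in chains as free. That it stays constant at equal c(transfer agent) was my guess.

Tuesday's has 0.200 mM of initiator, which gives 70.5% in chains. Saturday's has 0.600 mM, which gives 97.4%.

Last came the length. I guessed one chain per initiator, so at equal loading the length is the conversion over the loading: 70.5 for Tuesday's and 97.4 for Saturday's. Their ratio, 1.38, clears the margin of 10%, so I chose Saturday's.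

The forecast also chose Saturday's, but with 7 and 21, far below my lengths: “Chains are guessed as 2 mM agent plus initiator-derived chains”.

The flasks gave Saturday's, with 103 for Tuesday's and 144 for Saturday's.

    free monomer + initiator → living end + monomer in chains (k = 65.0 M⁻¹ min⁻¹)
    free monomer + living end → monomer in chains + living end, rate k2*[living end]*[free monomer] (k = 660 M⁻¹ min⁻¹)
    living end + transfer agent → dead chain (kL = 39.0 M⁻¹ min⁻¹)
    free monomer + initiator → spent initiator (k = 31.0 M⁻¹ min⁻¹)

Tuesday's ended with 0.135 mM of dead chain from 0.200 mM of initiator, and its length stood at 103 against my 70.5. Its free monomer stood at 30%, a reach of 6.02 mM⁻¹ against the 6.11 mM⁻¹ read from the south run. Saturday's flask with 0.4 mol% of initiator has 0.240 mM of it, so the reach left 23.1% of its free monomer, and that flask ended with 23.7%.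

The data stem from a simulated flask for an exercise; scatter was added.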